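**Plan**

- Retrosynthesis (eudesmane numbering; ring A = C1–C5 with C10, ring B = C5–C10): the C11–OOH group and the C6=C7 alkene go back to a C7=C11 isopropylidene enone (singlet-oxygen ene); the O3 ester and the C4 acetate go back to a 3α,4α-epoxide of a C3=C4 alkene.
- The C8 ketone next to C7, which carries the three-carbon C11 unit, is a pulegone-type motif. It is cut at C7–C8 into a C8 aldehyde on the C10 side chain and a prenyl group (C6–C7=C11) on C5, the two partners of a carbonyl-ene closure of ring B.
- Ring A is cut at C3=C4 (ring-closing metathesis), and the C5–C10 bond by an Ireland–Claisen rearrangement of geranyl 5-methylhex-4-enoate.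
- Forward order: ester, C5–C10 bond with both stereocentres, ring A, ring B, C8 ketone with C7=C11, epoxide, acetate, epoxy ester, hydroperoxide; the epoxy acid is made separately from tiglic acid.
- Stereochemistry: C5 and C10 come from the chiral boron enolate and the chair Claisen transition state, which also fixes the trans ring fusion. C3 and C4 come from α-face epoxidation anti to the C10 methyl and trans-diaxial opening. The side-chain epoxide comes from a Sharpless epoxidation. C7 and C8 of the ene product are transient.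

Key step: step 8

Assumption: the (S,S)-bromoborane is taken to be the antipode that leads to (2R,3R)-6; if the sense of induction is the opposite, the (R,R)-reagent is used and nothing else changes.

Remark: bicyclic compounds are named with eudesmane numbering; α is the face opposite to the C10 methyl group.

**Route**

Step 1
Reactants: 1 geraniol; 2 5-methylhex-4-enoic acid
Product: 3 geranyl 5-methylhex-4-enoate
Conditions: DCC, DMAP (cat.), CH2Cl2, 0 °C → rt
Reagents that add atoms: none
Why: Steglich esterification of an unhindered acid with a primary allylic alcohol; no stereocentre is formed and the E alkene of geraniol, which later decides the C10 configuration, is untouched.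

Step 2
Reactants: 3 geranyl 5-methylhex-4-enoate
Product: 6 (2R,3R)-3-ethenyl-3,7-dimethyl-2-(3-methylbut-2-en-1-yl)oct-6-enoic acid, via E(O) boron ketene acetal 4 (not isolated), via boryl carboxylate 5 (not isolated)
Conditions: (4S,5S)-2-bromo-1,3-bis[(3,5-bis(trifluoromethyl)phenyl)sulfonyl]-4,5-diphenyl-1,3,2-diazaborolidine (1.2 equiv), Et3N, toluene–hexane, −78 °C, then −20 → 4 °C, several days; H2O work-up
Reagents that add atoms: none
Why: Enantioselective boron-enolate Ireland–Claisen rearrangement: Et3N in the non-polar medium should give the enolate with the prenyl-bearing carbon trans to the O–B bond, which rearranges through a chair transition state with the (E)-allyl unit (C3 methyl axial) to set C5 and C10 in the (2R*,3R*) sense, the C2-symmetric diazaborolidine selecting the enantiomer.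

Step 3
Reactants: 6 (2R,3R)-3-ethenyl-3,7-dimethyl-2-(3-methylbut-2-en-1-yl)oct-6-enoic acid
Product: 8 (3R,4R)-4-ethenyl-4,8-dimethyl-3-(3-methylbut-2-en-1-yl)non-7-en-2-one, via dilithium gem-diolate 7 (not isolated)
Conditions: MeLi (2.5 equiv), Et2O, 0 °C → rt; inverse quench into cold 1 M HCl
Reagents that add atoms: methyllithium, [Li]C
Why: Addition of methyllithium to a lithium carboxylate stops at the gem-diolate 7, which releases the methyl ketone only on acidic quench (classical acid-to-methyl-ketone conversion), so over-addition and enolisation at C5 are not expected.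

Step 4
Reactants: 8 (3R,4R)-4-ethenyl-4,8-dimethyl-3-(3-methylbut-2-en-1-yl)non-7-en-2-one
Product: 9 (5S,6R)-6-ethenyl-2,6,10-trimethyl-5-(prop-1-en-2-yl)undeca-2,9-diene
Conditions: Cp2TiMe2 (2.5 equiv), toluene, 65 °C, dark
Reagents that add atoms: dimethyltitanocene, C[Ti](C)(C1C=CC=C1)C1C=CC=C1
Why: Petasis methylenation; the non-basic titanium methylidene should convert the hindered, enolisable ketone into the isopropenyl group without epimerising the adjacent C5 centre.

Step 5
Reactants: 9 (5S,6R)-6-ethenyl-2,6,10-trimethyl-5-(prop-1-en-2-yl)undeca-2,9-diene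
Product: 11 (3R,4S)-3,7-dimethyl-3-(4-methylpent-3-en-1-yl)-4-(prop-1-en-2-yl)oct-6-en-1-ol, via catechol boronate 10 (not isolated)
Conditions: catecholborane (1.2 equiv), RhCl(PPh3)3 (2 mol %), THF, 0 °C → rt; then NaOH, H2O2, 0 °C
Reagents that add atoms: hydrogen peroxide, OO
Why: Rhodium-catalysed hydroboration is much more sensitive to alkene substitution than the uncatalysed reaction, so the monosubstituted vinyl group should react anti-Markovnikov in preference to the isopropenyl and the two trisubstituted alkenes, and oxidation of boronate 10 gives the primary alcohol with no stereocentre affected.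

Step 6
Reactants: 11 (3R,4S)-3,7-dimethyl-3-(4-methylpent-3-en-1-yl)-4-(prop-1-en-2-yl)oct-6-en-1-ol
Product: 12 2-[(1R,2R)-1,3-dimethyl-2-(3-methylbut-2-en-1-yl)cyclohex-3-en-1-yl]ethan-1-ol
Conditions: second-generation Grubbs catalyst RuCl2(=CHPh)(PCy3)(H2IMes) (5 mol %), CH2Cl2, 40 °C
Reagents that add atoms: none
Why: Ring-closing metathesis of the isopropenyl group with the homoprenyl alkene closes the six-membered ring A as its trisubstituted C3=C4 alkene with loss of isobutene, whereas the C5 prenyl group could only give a four- or seven-membered ring and should stay; the free hydroxyl is tolerated.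

Step 7
Reactants: 12 2-[(1R,2R)-1,3-dimethyl-2-(3-methylbut-2-en-1-yl)cyclohex-3-en-1-yl]ethan-1-ol
Product: 13 2-[(1R,2R)-1,3-dimethyl-2-(3-methylbut-2-en-1-yl)cyclohex-3-en-1-yl]acetaldehyde
Conditions: Dess–Martin periodinane, NaHCO3, CH2Cl2, 0 °C → rt
Reagents that add atoms: none
Why: Dess–Martin oxidation of the primary alcohol under buffered conditions gives the aldehyde without acid that could trigger a premature Prins or ene reaction; the aldehyde sits on a quaternary carbon and cannot epimerise.

Step 8
Reactants: 13 2-[(1R,2R)-1,3-dimethyl-2-(3-methylbut-2-en-1-yl)cyclohex-3-en-1-yl]acetaldehyde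
Product: 15 eudesma-3,11-dien-8α-ol, via aluminium alkoxide 14 (not isolated)
Conditions: Me2AlCl (1.5 equiv), CH2Cl2, −78 → −20 °C; then 1 M HCl
Reagents that add atoms: none
Why: Me2AlCl activates the C8 aldehyde, C8 bonds to C7 of the prenyl alkene while a hydrogen of a C11 methyl group passes to oxygen in a Lewis-acid-promoted carbonyl-ene reaction of the citronellal-to-isopulegol kind, and the product complex loses methane to give alkoxide 14, which removes the proton source for Prins side reactions. Ring B (C5–C6–C7–C8–C9–C10) closes as a six-membered ring in a type 1 intramolecular ene mode (tether on the alkene carbon that forms the new bond) through a chair transition state. Because the prenyl and acetaldehyde chains are already trans on ring A, only the trans-fused decalin can form. C7 and C8 are set by the chair, with the isopropenyl group (7β) and the oxygen (8α) both equatorial; both centres are erased in steps 9 and 10, so their ratio does not matter. The selectivity needed is reaction at the prenyl alkene and not at the ring-A C3=C4 alkene. Closure onto C3 or C4 would need both chains axial and would give a bridged bicyclooctane, while the prenyl alkene is more nucleophilic, offers six allylic methyl hydrogens and reaches C8 through an unstrained chair.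

Step 9
Reactants: 15 eudesma-3,11-dien-8α-ol
Product: 16 eudesma-3,11-dien-8-one
Conditions: Dess–Martin periodinane, NaHCO3, CH2Cl2, 0 °C → rt
Reagents that add atoms: none
Why: Dess–Martin oxidation of the secondary alcohol to the ketone; the C8 stereocentre is removed and neither alkene is affected.

Step 10
Reactants: 16 eudesma-3,11-dien-8-one
Product: 17 eudesma-3,7(11)-dien-8-one
Conditions: NaOMe (0.2 equiv), MeOH, rt
Reagents that add atoms: none
Why: Base-mediated conjugation of a β,γ-unsaturated ketone through its dienolate (isopulegone-to-pulegone isomerisation) should give the tetrasubstituted exocyclic enone, erasing the C7 stereocentre while C5 and C10 are not enolisable.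

Step 11
Reactants: 17 eudesma-3,7(11)-dien-8-one
Product: 18 3α,4α-epoxyeudesm-7(11)-en-8-one
Conditions: mCPBA (1.05 equiv), NaHCO3, CH2Cl2, −10 → 0 °C
Reagents that add atoms: 3-chloroperoxybenzoic acid, OOC(=O)c1cccc(Cl)c1
Why: Prilezhaev epoxidation; the electron-rich trisubstituted C3=C4 alkene should react well ahead of the carbonyl-deactivated C7=C11 alkene, and the peracid is expected on the α face, anti to the axial C10 methyl, which sets C3 and C4 of the epoxide.

Step 12
Reactants: 18 3α,4α-epoxyeudesm-7(11)-en-8-one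
Product: 19 4β-acetoxy-3α-hydroxyeudesm-7(11)-en-8-one
Conditions: AcOH, NaOAc, 50 °C
Reagents that add atoms: acetic acid, CC(=O)O
Why: Acid-mediated acetolysis of the epoxide: the Fürst–Plattner trans-diaxial opening coincides with attack at the tertiary C4, so acetate should enter at C4 from the β face with inversion and leave the 3α-oxygen in place, and the diaxial arrangement blocks acyl migration.

Step 13
Reactants: 20 tiglic acid
Product: 21 (2E)-2-methylbut-2-en-1-ol
Conditions: LiAlH4, Et2O, 0 °C → rt
Reagents that add atoms: none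
Why: Hydride reduction of the unsaturated acid occurs at the carboxyl group only and keeps the E geometry that later places the two epoxide methyl groups cis.

Step 14
Reactants: 21 (2E)-2-methylbut-2-en-1-ol
Product: 22 [(2R,3R)-2,3-dimethyloxiran-2-yl]methanol
Conditions: Ti(OiPr)4 (10 mol %), D-(−)-diethyl tartrate (12 mol %), t-BuOOH, 4 Å molecular sieves, CH2Cl2, −20 °C
Reagents that add atoms: tert-butyl hydroperoxide, CC(C)(C)OO
Why: Sharpless asymmetric epoxidation; D-(−)-tartrate delivers oxygen to the face opposite to that chosen by L-(+)-tartrate (which gives 2S,3S products from E allylic alcohols), so the (2R,3R)-epoxy alcohol is expected.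

Step 15
Reactants: 22 [(2R,3R)-2,3-dimethyloxiran-2-yl]methanol
Product: 23 (2S,3R)-2,3-dimethyloxirane-2-carboxylic acid
Conditions: RuCl3·H2O (2 mol %), NaIO4, CCl4–MeCN–H2O, 0 °C → rt
Reagents that add atoms: water, O
Why: Ruthenium tetroxide oxidation (catalytic RuCl3 with periodate) takes a primary epoxy alcohol to the glycidic acid through the aldehyde hydrate without opening the epoxide; the descriptor at C2 changes from R to S only because the carboxyl group outranks C3.

Step 16
Reactants: 19 4β-acetoxy-3α-hydroxyeudesm-7(11)-en-8-one; 23 (2S,3R)-2,3-dimethyloxirane-2-carboxylic acid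
Product: 25 4β-acetoxy-8-oxoeudesm-7(11)-en-3α-yl (2S,3R)-2,3-dimethyloxirane-2-carboxylate, via mixed anhydride 24 (not isolated)
Conditions: 23, 2,4,6-trichlorobenzoyl chloride, Et3N, THF, rt; then 19, DMAP, toluene, rt → 40 °C
Reagents that add atoms: none
Why: Yamaguchi esterification; DMAP attacks the aliphatic carbonyl of mixed anhydride 24 and passes the epoxy acyl group to the hindered axial 3α-hydroxyl, the only free hydroxyl in 19, with no stereocentre touched.

Step 17
Reactants: 25 4β-acetoxy-8-oxoeudesm-7(11)-en-3α-yl (2S,3R)-2,3-dimethyloxirane-2-carboxylate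
Product: 26 4β-acetoxy-11-hydroperoxy-8-oxoeudesm-6-en-3α-yl (2S,3R)-2,3-dimethyloxirane-2-carboxylate
Conditions: O2, 5,10,15,20-tetraphenylporphyrin (cat.), CH2Cl2, visible light, −20 → 0 °C
Reagents that add atoms: dioxygen, O=O
Why: Schenck ene reaction of singlet oxygen with an s-cis enone; the geminal preference (hydrogen taken from the alkyl group on the carbonyl-bearing alkene carbon, here C6) should put the hydroperoxide on C11 and move the alkene to C6=C7 in conjugation with the C8 ketone, with no new stereocentre.

**Compound list**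

1 | geraniol, (2E)-3,7-dimethylocta-2,6-dien-1-ol | CC(C)=CCC/C(C)=C/CO | starting material
2 | 5-methylhex-4-enoic acid | CC(C)=CCCC(=O)O | starting material
3 | geranyl 5-methylhex-4-enoate | CC(C)=CCCC(=O)OC/C=C(\C)CCC=C(C)C | intermediate
4 | E(O) boron ketene acetal of 3 (prenyl CH2 trans to O–B; boron in the (4S,5S)-diazaborolidine) | CC(C)=CC/C=C(/OB1N(S(=O)(=O)c2cc(cc(c2)C(F)(F)F)C(F)(F)F)[C@@H](c2ccccc2)[C@H](c2ccccc2)N1S(=O)(=O)c1cc(cc(c1)C(F)(F)F)C(F)(F)F)\OC/C=C(\C)CCC=C(C)C | intermediate (not isolated)
5 | boryl carboxylate of acid 6 | CC(C)=CC[C@@H](C(=O)OB1N(S(=O)(=O)c2cc(cc(c2)C(F)(F)F)C(F)(F)F)[C@@H](c2ccccc2)[C@H](c2ccccc2)N1S(=O)(=O)c1cc(cc(c1)C(F)(F)F)C(F)(F)F)[C@@](C)(C=C)CCC=C(C)C | intermediate (not isolated)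
6 | (2R,3R)-3-ethenyl-3,7-dimethyl-2-(3-methylbut-2-en-1-yl)oct-6-enoic acid | CC(C)=CC[C@@H](C(=O)O)[C@@](C)(C=C)CCC=C(C)C | intermediate
7 | dilithium gem-diolate of ketone 8 | CC(O[Li])(O[Li])[C@H](CC=C(C)C)[C@@](C)(C=C)CCC=C(C)C | intermediate (not isolated)
8 | (3R,4R)-4-ethenyl-4,8-dimethyl-3-(3-methylbut-2-en-1-yl)non-7-en-2-one | CC(=O)[C@H](CC=C(C)C)[C@@](C)(C=C)CCC=C(C)C | intermediate
9 | (5S,6R)-6-ethenyl-2,6,10-trimethyl-5-(prop-1-en-2-yl)undeca-2,9-diene | CC(=C)[C@H](CC=C(C)C)[C@@](C)(C=C)CCC=C(C)C | intermediate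
10 | catechol boronate corresponding to alcohol 11 (benzodioxaborolyl in place of OH) | CC(=C)[C@H](CC=C(C)C)[C@@](C)(CCB1Oc2ccccc2O1)CCC=C(C)C | intermediate (not isolated)
11 | (3R,4S)-3,7-dimethyl-3-(4-methylpent-3-en-1-yl)-4-(prop-1-en-2-yl)oct-6-en-1-ol | CC(=C)[C@H](CC=C(C)C)[C@@](C)(CCO)CCC=C(C)C | intermediate
12 | 2-[(1R,2R)-1,3-dimethyl-2-(3-methylbut-2-en-1-yl)cyclohex-3-en-1-yl]ethan-1-ol | OCC[C@@]1(C)CCC=C(C)[C@@H]1CC=C(C)C | intermediate
13 | 2-[(1R,2R)-1,3-dimethyl-2-(3-methylbut-2-en-1-yl)cyclohex-3-en-1-yl]acetaldehyde | O=CC[C@@]1(C)CCC=C(C)[C@@H]1CC=C(C)C | intermediate (precursor of the key step)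
14 | chloro(methyl)aluminium alkoxide of 15 | CC1=CCC[C@]2(C)C[C@H](O[Al](C)Cl)[C@@H](C(C)=C)C[C@@H]12 | intermediate (not isolated)
15 | eudesma-3,11-dien-8α-ol (5α-H, 7β-isopropenyl, 10β-methyl); (2S,3R,4aR,8aR)-5,8a-dimethyl-3-(prop-1-en-2-yl)-1,2,3,4,4a,7,8,8a-octahydronaphthalen-2-ol | CC1=CCC[C@]2(C)C[C@H](O)[C@@H](C(C)=C)C[C@@H]12 | intermediate (product of the key step)
16 | eudesma-3,11-dien-8-one (5α-H, 7α-H, 10β-methyl) | CC1=CCC[C@]2(C)CC(=O)[C@@H](C(C)=C)C[C@@H]12 | intermediate
17 | eudesma-3,7(11)-dien-8-one (5α-H, 10β-methyl) | CC1=CCC[C@]2(C)CC(=O)C(=C(C)C)C[C@@H]12 | intermediate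
18 | 3α,4α-epoxyeudesm-7(11)-en-8-one | C[C@@]12O[C@@H]1CC[C@]3(C)CC(=O)C(=C(C)C)C[C@@H]23 | intermediate
19 | 4β-acetoxy-3α-hydroxyeudesm-7(11)-en-8-one | CC(=O)O[C@]1(C)[C@@H]2CC(=C(C)C)C(=O)C[C@@]2(C)CC[C@H]1O | intermediate
20 | tiglic acid, (2E)-2-methylbut-2-enoic acid | C/C=C(\C)C(=O)O | starting material
21 | (2E)-2-methylbut-2-en-1-ol | C/C=C(\C)CO | intermediate
22 | [(2R,3R)-2,3-dimethyloxiran-2-yl]methanol | OC[C@@]1(C)O[C@@H]1C | intermediate
23 | (2S,3R)-2,3-dimethyloxirane-2-carboxylic acid | OC(=O)[C@@]1(C)O[C@@H]1C | intermediate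
24 | mixed anhydride of 23 with 2,4,6-trichlorobenzoic acid | O=C(OC(=O)c1c(Cl)cc(Cl)cc1Cl)[C@@]1(C)O[C@@H]1C | intermediate (not isolated)
25 | 4β-acetoxy-8-oxoeudesm-7(11)-en-3α-yl (2S,3R)-2,3-dimethyloxirane-2-carboxylate | CC(=O)O[C@]1(C)[C@@H]2CC(=C(C)C)C(=O)C[C@@]2(C)CC[C@H]1OC(=O)[C@@]1(C)O[C@@H]1C | intermediate
26 | 4β-acetoxy-11-hydroperoxy-8-oxoeudesm-6-en-3α-yl (2S,3R)-2,3-dimethyloxirane-2-carboxylate (5α-H, 10β-methyl; 3R,4R,5R,10R) | CC(=O)O[C@]1(C)[C@@H]2C=C(C(C)(C)OO)C(=O)C[C@@]2(C)CC[C@H]1OC(=O)[C@@]1(C)O[C@@H]1C | target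

**Step count**

Total: 17 steps. Longest linear sequence: 14 steps (steps 1–12, 16 and 17); steps 13–15 make the epoxy acid.

**Steps most likely to fail, with fallbacks**

Step 17. The risk is poor regioselectivity of hydrogen abstraction: the C12 and C13 methyl hydrogens can compete with H6, which puts the oxygen on C7. Conversion of the electron-poor enone may also be slow, so that the product and the epoxy ester stay long under sensitiser and light. The fallback moves the oxygenation ahead of the convergent esterification and carries the hydroperoxide masked, so that regioisomers are removed before acid 23 is invested. It sets out from 19. Photooxygenation under the conditions of step 17 should give 4β-acetoxy-11-hydroperoxy-3α-hydroxyeudesm-6-en-8-one F1. TBSCl and imidazole in DMF at 0 °C should silylate the unhindered, more acidic hydroperoxide in preference to the hindered axial 3α-hydroxyl and give the tert-butyldimethylsilyl peroxide F2. Yamaguchi esterification with 23 through 24 then gives the silyl peroxide ester F3. HF·pyridine in THF at 0 °C cleaves the O–Si bond and the sequence comes back to the route at 26.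

Step 12. The risk is loss of a proton from the developing tertiary C4 cation (giving allylic alcohols), or a hydride shift to a ketone, outrunning capture by acetic acid. The fallback separates opening from acetylation and sets out from 18. Dilute HClO4 in THF–H2O, where water is present in large excess, should open the epoxide trans-diaxially to 3α,4β-dihydroxyeudesm-7(11)-en-8-one F4. Ac2O with catalytic Sc(OTf)3 in MeCN at −20 °C acetylates both hydroxyls to give 3α,4β-diacetoxyeudesm-7(11)-en-8-one F5. K2CO3 in MeOH at 0 °C then removes the secondary acetate, which is cleaved much faster than the tertiary one, and the sequence comes back to the route at 19.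

Step 5. The risk is incomplete discrimination between the vinyl group on the quaternary carbon and the isopropenyl group, so that both terminal alkenes are hydroborated. The fallback hydroborates before the isopropenyl group exists and sets out from acid 6. 9-BBN in THF (excess, the acid taking up the first equivalent; the trisubstituted alkenes are inert), followed by NaOH and H2O2 and acidification, should give (3R,4R)-4-methyl-3-(3-methylbut-2-en-1-yl)-4-(4-methylpent-3-en-1-yl)oxan-2-one F6. MeLi (1 equiv) in THF at −78 °C opens the lactone to (3R,4R)-4-(2-hydroxyethyl)-4,8-dimethyl-3-(3-methylbut-2-en-1-yl)non-7-en-2-one F7, which may rest as its cyclic hemiketal. Wittig methylenation with excess Ph3P=CH2 (from Ph3PCH3Br and KOt-Bu, toluene, 80 °C) then gives the isopropenyl alcohol, and the sequence comes back to the route at 11.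

**Further compounds**

F1 | step 17 | 4β-acetoxy-11-hydroperoxy-3α-hydroxyeudesm-6-en-8-one | CC(=O)O[C@]1(C)[C@@H]2C=C(C(C)(C)OO)C(=O)C[C@@]2(C)CC[C@H]1O
F2 | step 17 | 4β-acetoxy-11-(tert-butyldimethylsilylperoxy)-3α-hydroxyeudesm-6-en-8-one | CC(=O)O[C@]1(C)[C@@H]2C=C(C(C)(C)OO[Si](C)(C)C(C)(C)C)C(=O)C[C@@]2(C)CC[C@H]1O
F3 | step 17 | 4β-acetoxy-11-(tert-butyldimethylsilylperoxy)-8-oxoeudesm-6-en-3α-yl (2S,3R)-2,3-dimethyloxirane-2-carboxylate | CC(=O)O[C@]1(C)[C@@H]2C=C(C(C)(C)OO[Si](C)(C)C(C)(C)C)C(=O)C[C@@]2(C)CC[C@H]1OC(=O)[C@@]1(C)O[C@@H]1C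
F4 | step 12 | 3α,4β-dihydroxyeudesm-7(11)-en-8-one | O[C@]1(C)[C@@H]2CC(=C(C)C)C(=O)C[C@@]2(C)CC[C@H]1O
F5 | step 12 | 3α,4β-diacetoxyeudesm-7(11)-en-8-one | CC(=O)O[C@]1(C)[C@@H]2CC(=C(C)C)C(=O)C[C@@]2(C)CC[C@H]1OC(C)=O
F6 | step 5 | (3R,4R)-4-methyl-3-(3-methylbut-2-en-1-yl)-4-(4-methylpent-3-en-1-yl)oxan-2-one | O=C1OCC[C@@](C)(CCC=C(C)C)[C@H]1CC=C(C)C
F7 | step 5 | (3R,4R)-4-(2-hydroxyethyl)-4,8-dimethyl-3-(3-methylbut-2-en-1-yl)non-7-en-2-one | CC(=O)[C@H](CC=C(C)C)[C@@](C)(CCO)CCC=C(C)C
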